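**Retrosynthetic overview**
- The diol comes from LiAlH4 reduction of the cis-fused C9/C9′ lactone. That lactone is the thermodynamic C2 epimer of the trans-fused lactone released from a 1,2-cis-2,3-trans tetralin-2-carboxamide.
- Key disconnection C1–C8a (ring B). In the seco-lignan the benzylic methylene C1 is beta to the C9 carbonyl, while the other benzylic methylene C4 is gamma. An N,N-bidentate 8-aminoquinoline amide on C9 can therefore hold palladium in a five-membered ring Pd–N–C9–C2–C1 only at C1, and an iodide on C8a of ring A then closes ring B.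
- The seco amide comes from a trans-2,3-dibenzylbutyrolactone. C3 is set by Evans benzylation of a succinate imide with the ring A bromide, and C2 by anti alkylation of the lactone enolate with the trimethoxybenzyl halide.
- The ring A bromide comes from 5-hydroxyvanillin by MOM protection, reduction, directed ortho-lithiation–iodination next to the C8 OMOM group, and Appel bromination.
- Ring order: both arenes are bought, a temporary butyrolactone is made and opened, ring B closes in the key step, and a second temporary lactone corrects C2 before it is reduced.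

Key step: step 11

Remark: tetralin numbering is used for all compounds, open-chain ones included (C1 aryl-bearing carbon, C2 and C3 bearing C9 and C9′, C4 methylene, ring A = C4a–C8a). Read this way the target is (1S,2R,3S), that is 1,2-trans and 2,3-cis. ArA = 2-iodo-5-methoxy-3,4-bis(methoxymethoxy)phenyl (iodine on C8a), ArC = 3,4,5-trimethoxyphenyl, Q = quinolin-8-yl.

Step 1
Reactants: 1 5-hydroxyvanillin (3,4-dihydroxy-5-methoxybenzaldehyde)
Product: 2 3-methoxy-4,5-bis(methoxymethoxy)benzaldehyde
Conditions: MOMCl (3 equiv), iPr2NEt (4 equiv), CH2Cl2, 0 °C → rt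
Reagents that add atoms: chloromethyl methyl ether (MOMCl), COCCl
Why: Williamson-type O-alkylation of both phenols with the reactive alpha-chloro ether gives acetal ethers that survive bases, hydrides and organolithiums and later steer the lithiation.

Step 2
Reactants: 2 3-methoxy-4,5-bis(methoxymethoxy)benzaldehyde
Product: 3 [3-methoxy-4,5-bis(methoxymethoxy)phenyl]methanol
Conditions: NaBH4, MeOH, 0 °C
Reagents that add atoms: none
Why: Borohydride reduction converts the aldehyde into the benzylic alcohol and leaves the acetal ethers untouched.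

Step 3
Reactants: 3 [3-methoxy-4,5-bis(methoxymethoxy)phenyl]methanol
Product: 5 [2-iodo-5-methoxy-3,4-bis(methoxymethoxy)phenyl]methanol (ArA-CH2OH), via dilithio species 4 (not isolated)
Conditions: n-BuLi (2.3 equiv), THF, −20 → 0 °C; I2 (1.3 equiv), THF, −78 °C → rt; aq. Na2S2O3
Reagents that add atoms: iodine, II
Why: In this directed ortho-metalation the second equivalent of n-BuLi should remove the ring hydrogen flanked by the lithium alkoxide arm and the chelating OMOM group rather than the one next to the weaker OMe director, and iodine traps the aryllithium at the future C8a.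

Step 4
Reactants: 5 ArA-CH2OH
Product: 6 1-(bromomethyl)-2-iodo-5-methoxy-3,4-bis(methoxymethoxy)benzene (ArA-CH2Br)
Conditions: CBr4, PPh3, CH2Cl2, 0 °C
Reagents that add atoms: carbon tetrabromide, BrC(Br)(Br)Br
Why: The Appel reaction replaces the benzylic hydroxyl by bromide under nearly neutral conditions that spare the MOM ethers and the aryl iodide.

Step 5
Reactants: 7 (S)-4-benzyloxazolidin-2-one; 8 methyl 4-chloro-4-oxobutanoate
Product: 10 methyl 4-[(4S)-4-benzyl-2-oxooxazolidin-3-yl]-4-oxobutanoate, via N-lithio oxazolidinone 9 (not isolated)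
Conditions: 7, n-BuLi (1.0 equiv), THF, −78 °C; then 8, −78 → 0 °C
Reagents that add atoms: none
Why: N-acylation of the lithiated oxazolidinone occurs at the acid chloride much faster than at the methyl ester.

Step 6
Reactants: 10 succinate imide; 6 ArA-CH2Br
Product: 12 methyl (3S)-4-[(4S)-4-benzyl-2-oxooxazolidin-3-yl]-3-(ArA-methyl)-4-oxobutanoate, via chelated Z sodium enolate 11 (not isolated)
Conditions: NaN(SiMe3)2 (1.1 equiv), THF, −78 °C; then 6, −78 → −30 °C
Reagents that add atoms: none
Why: In this Evans alkylation the enolate forms at the more acidic imide alpha carbon rather than next to the ester, and the bromide approaches the chelated Z enolate anti to the 4-benzyl group, which sets C3 as (S).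

Step 7
Reactants: 12 alkylated imide
Product: 14 (4S)-4-(ArA-methyl)dihydrofuran-2(3H)-one, via gamma-hydroxy ester 13 (not isolated)
Conditions: NaBH4 (4 equiv), THF/H2O 4:1, 0 °C → rt; aq. citric acid to pH 4
Reagents that add atoms: none
Why: Reductive auxiliary removal by borohydride takes the activated exocyclic imide carbonyl (C9′) to the alcohol while the methyl ester and the iodide stay, and the gamma-hydroxy ester closes by 5-exo-trig lactonisation without touching C3.

Step 8
Reactants: 14 (4S)-lactone; 15 3,4,5-trimethoxybenzyl chloride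
Product: 18 (3S,4S)-4-(ArA-methyl)-3-(ArC-methyl)dihydrofuran-2(3H)-one (trans), via 3,4,5-trimethoxybenzyl iodide 16 (not isolated), via lithium enolate 17 (not isolated)
Conditions: 15, NaI, acetone, rt, solvent changed to THF (gives 16); 14, LiN(SiMe3)2 (1.1 equiv), THF, −78 °C (gives 17); then 16, DMPU, −78 → −30 °C
Reagents that add atoms: none
Why: Finkelstein exchange makes the halide reactive enough for low temperature, and the lactone enolate is alkylated on the face anti to the C3 substituent, which sets C2 as (S) with the usual trans relationship of dibenzylbutyrolactones.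

Step 9
Reactants: 18 trans-lactone; 19 8-aminoquinoline
Product: 21 (2S,3S)-4-hydroxy-3-(ArA-methyl)-N-Q-2-(ArC-methyl)butanamide, via dimethylaluminium quinolin-8-ylamide 20 (not isolated)
Conditions: 19 (3 equiv), AlMe3 (3 equiv), CH2Cl2, 0 °C → rt (gives 20); then 18, 40 °C; aq. KNaC4H4O6
Reagents that add atoms: none
Why: In this Weinreb-type aminolysis the aluminium amide makes the weakly nucleophilic arylamine open the lactone at C9 under non-enolising conditions, so C2 and C3 are kept.

Step 10
Reactants: 21 hydroxy amide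
Product: 22 (2S,3S)-4-(tert-butyldimethylsilyloxy)-3-(ArA-methyl)-N-Q-2-(ArC-methyl)butanamide
Conditions: TBSCl, imidazole, DMF, rt
Reagents that add atoms: tert-butyldimethylsilyl chloride (TBSCl), CC(C)(C)[Si](C)(C)Cl
Why: Silylation of the primary alcohol blocks relactonisation and alcohol oxidation at the temperature of the key step.

Step 11
Reactants: 22 seco amide
Product: 25 (1S,2S,3S)-3-(tert-butyldimethylsilyloxymethyl)-6-methoxy-7,8-bis(methoxymethoxy)-N-Q-1-ArC-1,2,3,4-tetrahydronaphthalene-2-carboxamide (1,2-cis-2,3-trans), via five-membered palladacycle 23 (not isolated), via tetravalent palladium aryl iodide complex 24 (not isolated)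
Conditions: Pd(OAc)2 (15 mol %), Ag2CO3 (1.5 equiv), (BnO)2P(O)OH (30 mol %), t-AmylOH, 0.005 M, 110 °C, Ar, dark
Reagents that add atoms: none
Why: Proposed new method: the deprotonated amide nitrogen and the quinoline nitrogen bind divalent palladium, a phosphate- or carbonate-assisted concerted metalation–deprotonation cleaves one C1–H bond to give palladacycle 23 (Pd–N–C9–C2–C1), the tethered C8a–I bond adds oxidatively to give the tetravalent palladium species 24, and C–C reductive elimination with retention at C1 forms C1–C8a while Ag2CO3 takes up iodide and the proton. The closest known reaction type is the 8-aminoquinoline-directed beta-C(sp3)–H arylation of benzylic methylenes with aryl iodides, which is established between two molecules and for macrocyclisation but not for a six-membered carbocycle. Ring B closes as a six-membered ring by reductive elimination from a seven-membered metallacycle (Pd, C1, C2, C3, C4, C4a, C8a) bridged across the five-membered chelate. The new stereocentre C1 is controlled by C2, because the palladacycle with ArC on C1 trans to the C3 chain on C2 is favoured, the iodoarene can reach palladium only from the face that carries C3 and is free of ArC, and retention then gives (1S) with the aryl group cis to C9. The step needs a choice between the benzylic carbons C1 and C4, which is secured because C1 is beta and C4 gamma to C9 and the other beta carbon C3 is a methine that resists palladation, and the 0.005 M dilution should favour ring closure over oligomerisation.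

Step 12
Reactants: 25 tetralin amide
Product: 26 N-Boc derivative of 25 (tert-butyl N-acyl-N-Q-carbamate, 1S,2S,3S)
Conditions: Boc2O (4 equiv), DMAP (1 equiv), MeCN, 50 °C
Reagents that add atoms: di-tert-butyl dicarbonate (Boc2O), CC(C)(C)OC(=O)OC(=O)OC(C)(C)C
Why: DMAP-catalysed N-acylation turns the secondary amide into a twisted, imide-like N-acyl carbamate, the usual activation for removing the aminoquinoline group.

Step 13
Reactants: 26 N-Boc amide
Product: 29 (1S,2R,3S) cis-fused C9/C9′ gamma-lactone of the 6-methoxy-7,8-bis(methoxymethoxy)-1-ArC-tetralin (1,2-trans-2,3-cis), via desilylated N-Boc amide 27 (not isolated), via trans-fused lactone 28 (not isolated)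
Conditions: Bu4NF (1.5 equiv), THF, 0 °C → rt; then DBU (1 equiv), rt → 40 °C
Reagents that add atoms: none
Why: Fluoride desilylation frees the C9′ alkoxide, which attacks the activated C9 carbonyl in a 5-exo-trig acyl transfer and expels the carbamate anion, and DBU then equilibrates C2 through the lactone enolate to the less strained cis-fused ring (the drive known from the podophyllotoxin-to-picropodophyllin epimerisation), inverting C2 to (R).

Step 14
Reactants: 29 cis-fused lactone
Product: 30 (1S,2R,3S)-2,3-bis(hydroxymethyl)-6-methoxy-7,8-bis(methoxymethoxy)-1-ArC-1,2,3,4-tetrahydronaphthalene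
Conditions: LiAlH4 (3 equiv), THF, 0 °C → rt; aq. KNaC4H4O6
Reagents that add atoms: none
Why: Hydride reduction of the lactone to the 1,4-diol is faster than enolisation and starts from the thermodynamic C2 epimer, so the three stereocentres are kept and the MOM ethers survive.

Step 15
Reactants: 30 bis-MOM diol
Product: 31 target (1S,2R,3S)-7,8-dihydroxy-2,3-bis(hydroxymethyl)-6-methoxy-1-ArC-1,2,3,4-tetrahydronaphthalene
Conditions: 3 M aq. HCl, MeOH, 40 °C, Ar
Reagents that add atoms: none
Why: Acid-catalysed acetal exchange with methanol removes both aryl MOM ethers under conditions too mild for cyclodehydration of the diol, and no stereocentre carries a leaving group or an acidic hydrogen.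

**Compound list**
1 | 5-hydroxyvanillin | COc1cc(C=O)cc(O)c1O | starting material
2 | 3-methoxy-4,5-bis(methoxymethoxy)benzaldehyde | COCOc1cc(C=O)cc(OC)c1OCOC | intermediate
3 | [3-methoxy-4,5-bis(methoxymethoxy)phenyl]methanol | COCOc1cc(CO)cc(OC)c1OCOC | intermediate
4 | lithium [2-lithio-5-methoxy-3,4-bis(methoxymethoxy)phenyl]methoxide | [Li]OCc1cc(OC)c(OCOC)c(OCOC)c1[Li] | intermediate
5 | [2-iodo-5-methoxy-3,4-bis(methoxymethoxy)phenyl]methanol | OCc1cc(OC)c(OCOC)c(OCOC)c1I | intermediate
6 | 1-(bromomethyl)-2-iodo-5-methoxy-3,4-bis(methoxymethoxy)benzene | BrCc1cc(OC)c(OCOC)c(OCOC)c1I | intermediate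
7 | (S)-4-benzyloxazolidin-2-one | O=C1N[C@@H](Cc2ccccc2)CO1 | starting material
8 | methyl 4-chloro-4-oxobutanoate | COC(=O)CCC(=O)Cl | starting material
9 | N-lithio-(S)-4-benzyloxazolidin-2-one | [Li]N1[C@@H](Cc2ccccc2)COC1=O | intermediate
10 | methyl 4-[(4S)-4-benzyl-2-oxooxazolidin-3-yl]-4-oxobutanoate | COC(=O)CCC(=O)N1[C@@H](Cc2ccccc2)COC1=O | intermediate
11 | Z sodium enolate of 10 | [Na+].[O-]/C(=C\CC(=O)OC)N1[C@@H](Cc2ccccc2)COC1=O | intermediate
12 | methyl (3S)-4-[(4S)-4-benzyl-2-oxooxazolidin-3-yl]-3-(ArA-methyl)-4-oxobutanoate | COC(=O)C[C@H](Cc1cc(OC)c(OCOC)c(OCOC)c1I)C(=O)N1[C@@H](Cc2ccccc2)COC1=O | intermediate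
13 | methyl (3S)-4-hydroxy-3-(ArA-methyl)butanoate | COC(=O)C[C@H](Cc1cc(OC)c(OCOC)c(OCOC)c1I)CO | intermediate
14 | (4S)-4-(ArA-methyl)dihydrofuran-2(3H)-one | O=C1C[C@H](Cc2cc(OC)c(OCOC)c(OCOC)c2I)CO1 | intermediate
15 | 3,4,5-trimethoxybenzyl chloride | COc1cc(CCl)cc(OC)c1OC | starting material
16 | 3,4,5-trimethoxybenzyl iodide | COc1cc(CI)cc(OC)c1OC | intermediate
17 | lithium enolate of 14 | [Li]OC1=C[C@H](Cc2cc(OC)c(OCOC)c(OCOC)c2I)CO1 | intermediate
18 | (3S,4S)-4-(ArA-methyl)-3-(ArC-methyl)dihydrofuran-2(3H)-one | O=C1[C@@H](Cc2cc(OC)c(OC)c(OC)c2)[C@H](Cc2cc(OC)c(OCOC)c(OCOC)c2I)CO1 | intermediate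
19 | 8-aminoquinoline | Nc1cccc2cccnc12 | starting material
20 | dimethylaluminium quinolin-8-ylamide | C[Al](C)Nc1cccc2cccnc12 | intermediate
21 | (2S,3S)-4-hydroxy-3-(ArA-methyl)-N-Q-2-(ArC-methyl)butanamide | O=C(Nc1cccc2cccnc12)[C@@H](Cc1cc(OC)c(OC)c(OC)c1)[C@@H](CO)Cc1cc(OC)c(OCOC)c(OCOC)c1I | intermediate
22 | (2S,3S)-4-(tert-butyldimethylsilyloxy)-3-(ArA-methyl)-N-Q-2-(ArC-methyl)butanamide | O=C(Nc1cccc2cccnc12)[C@@H](Cc1cc(OC)c(OC)c(OC)c1)[C@@H](CO[Si](C)(C)C(C)(C)C)Cc1cc(OC)c(OCOC)c(OCOC)c1I | intermediate
23 | trans-substituted five-membered C1 palladacycle of 22 (divalent palladium, fourth site solvent) | CC(C)(C)[Si](C)(C)OC[C@@H](Cc1cc(OC)c(OCOC)c(OCOC)c1I)[C@H]1C(=O)N2c3cccc4ccc[n+](c34)[Pd-]2[C@@H]1c1cc(OC)c(OC)c(OC)c1 | intermediate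
24 | bridged aryl iodide complex of tetravalent palladium (C1, C8a, I and both nitrogens on Pd) | CC(C)(C)[Si](C)(C)OC[C@H]1Cc2cc(OC)c(OCOC)c(OCOC)c2[Pd-]67(I)[C@H](c3cc(OC)c(OC)c(OC)c3)[C@@H]1C(=O)N6c1cccc3ccc[n+]7c13 | intermediate
25 | (1S,2S,3S) 1,2-cis-2,3-trans tetralin-2-carboxamide | COc1cc2c(c(OCOC)c1OCOC)[C@H](c1cc(OC)c(OC)c(OC)c1)[C@H](C(=O)Nc1cccc3cccnc13)[C@@H](CO[Si](C)(C)C(C)(C)C)C2 | intermediate
26 | N-Boc derivative of 25 | COc1cc2c(c(OCOC)c1OCOC)[C@H](c1cc(OC)c(OC)c(OC)c1)[C@H](C(=O)N(C(=O)OC(C)(C)C)c1cccc3cccnc13)[C@@H](CO[Si](C)(C)C(C)(C)C)C2 | intermediate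
27 | desilylated N-Boc amide | COc1cc2c(c(OCOC)c1OCOC)[C@H](c1cc(OC)c(OC)c(OC)c1)[C@H](C(=O)N(C(=O)OC(C)(C)C)c1cccc3cccnc13)[C@@H](CO)C2 | intermediate
28 | (1S,2S,3S) trans-fused lactone | COc1cc2c(c(OCOC)c1OCOC)[C@H](c1cc(OC)c(OC)c(OC)c1)[C@@H]1C(=O)OC[C@H]1C2 | intermediate
29 | (1S,2R,3S) cis-fused lactone | COc1cc2c(c(OCOC)c1OCOC)[C@H](c1cc(OC)c(OC)c(OC)c1)[C@H]1C(=O)OC[C@H]1C2 | intermediate
30 | (1S,2R,3S) bis-MOM diol | COc1cc2c(c(OCOC)c1OCOC)[C@H](c1cc(OC)c(OC)c(OC)c1)[C@@H](CO)[C@@H](CO)C2 | intermediate
31 | CNP0188980.1 | COc1cc2c(c(O)c1O)[C@H](c1cc(OC)c(OC)c(OC)c1)[C@@H](CO)[C@@H](CO)C2 | target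

**Step count**
- Total step count: 15.
- Longest linear sequence: 14 steps (steps 1–4 and 6–15, from 5-hydroxyvanillin).

**Steps most likely to fail**

**Step 11.**
- Risk: oxidative addition of the doubly ortho-flanked C8a–I bond to the palladacycle may be too slow inside the bridged geometry. Hydrodeiodination, C–N reductive elimination or intermolecular arylation could then overtake ring closure.
- Fallback, from 14 back to 29, forming the same C1–C8a bond by a radical conjugate cyclisation: the enolate of 14 (LiN(SiMe3)2, THF, −78 °C) is added to 3,4,5-trimethoxybenzaldehyde to give the aldol adduct F1 as both carbinol epimers. MsCl/Et3N converts it into the mesylate F2, and DBU eliminates this to the (E)-benzylidene lactone F3.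
- Bu3SnH and AIBN in dilute toluene at 80 °C then generate the C8a aryl radical. It should add 6-endo-trig to C1, the polarity-matched and less substituted beta carbon of the unsaturated lactone.
- The C4 tether allows attack on one alkene face only, which with the E geometry places ArC trans to C9′. The C2 radical takes up hydrogen to give 28 and 29, and DBU converges the mixture on 29.

**Step 13.**
- Risk: the freed alkoxide may attack the carbamate carbonyl instead of C9 (Boc transfer), or closure of the strained trans-fused ring may lag behind cleavage of the activated amide by adventitious water.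
- Fallback, from 25 back to 31, without Boc activation: CF3CO2H/H2O/THF at 60 °C removes the silyl and MOM groups and drives an acid-promoted N-to-O acyl transfer, with the protonated aminoquinoline as leaving group, to the catechol trans-fused lactone F4.
- NaOAc in refluxing EtOH under argon epimerises C2 to the catechol cis-fused lactone F5, and excess LiAlH4 in THF gives 31 directly.

**Step 3.**
- Risk: competing lithiation next to the methoxy group would place the iodine on the wrong ortho carbon.
- Fallback, from 1 back to 5, replacing metalation by electrophilic substitution: Ac2O/pyridine gives 3,4-diacetoxy-5-methoxybenzaldehyde F6, in which the methoxy group is the only strong donor.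
- N-iodosuccinimide in CF3CO2H should therefore iodinate para to the methoxy group, the same acetate switch that sends halogenation of O-acetylvanillin para to its methoxy group. This gives 3,4-diacetoxy-2-iodo-5-methoxybenzaldehyde F7.
- K2CO3/MeOH frees 3,4-dihydroxy-2-iodo-5-methoxybenzaldehyde F8. MOMCl/iPr2NEt gives 2-iodo-5-methoxy-3,4-bis(methoxymethoxy)benzaldehyde F9, and NaBH4 gives 5.

**Further compounds**
F1 | step 11 | (3R,4S)-3-[hydroxy(ArC)methyl]-4-(ArA-methyl)dihydrofuran-2(3H)-one, both carbinol epimers | O=C1[C@@H](C(O)c2cc(OC)c(OC)c(OC)c2)[C@H](Cc2cc(OC)c(OCOC)c(OCOC)c2I)CO1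
F2 | step 11 | mesylate of F1 | O=C1[C@@H](C(OS(C)(=O)=O)c2cc(OC)c(OC)c(OC)c2)[C@H](Cc2cc(OC)c(OCOC)c(OCOC)c2I)CO1
F3 | step 11 | (3E,4S)-4-(ArA-methyl)-3-(3,4,5-trimethoxybenzylidene)dihydrofuran-2(3H)-one | O=C1OC[C@@H](Cc2cc(OC)c(OCOC)c(OCOC)c2I)/C1=C\c1cc(OC)c(OC)c(OC)c1
F4 | step 13 | (1S,2S,3S) 7,8-dihydroxy trans-fused lactone | COc1cc2c(c(O)c1O)[C@H](c1cc(OC)c(OC)c(OC)c1)[C@@H]1C(=O)OC[C@H]1C2
F5 | step 13 | (1S,2R,3S) 7,8-dihydroxy cis-fused lactone | COc1cc2c(c(O)c1O)[C@H](c1cc(OC)c(OC)c(OC)c1)[C@H]1C(=O)OC[C@H]1C2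
F6 | step 3 | 3,4-diacetoxy-5-methoxybenzaldehyde | COc1cc(C=O)cc(OC(C)=O)c1OC(C)=O
F7 | step 3 | 3,4-diacetoxy-2-iodo-5-methoxybenzaldehyde | COc1cc(C=O)c(I)c(OC(C)=O)c1OC(C)=O
F8 | step 3 | 3,4-dihydroxy-2-iodo-5-methoxybenzaldehyde | COc1cc(C=O)c(I)c(O)c1O
F9 | step 3 | 2-iodo-5-methoxy-3,4-bis(methoxymethoxy)benzaldehyde | COCOc1c(I)c(C=O)cc(OC)c1OCOC
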